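**Retrosynthetic overview**
- The seven-membered lactone (ring B) is opened at the aryl–C(=O) bond: an aryl bromide on ring A plus CO, closed last by Pd-catalysed carbonylative lactonisation onto the ring C phenol.
- The diaryl ether is cut next: SNAr of the ring C phenol on a ring A aryl fluoride (3-bromo-2-fluoro-6-methoxy-4-methylbenzaldehyde, made from 2,6-difluoro-4-methylbenzaldehyde by NaOMe, then NBS).
- Key C–C bond, aryl–C(=O) of the chromanone: 2-methoxy-6-methyl-1,4-benzoquinone plus prenal under light. The formyl carbon reacts with reversed polarity as a nucleophilic acyl radical (an acyl-anion equivalent) at the electrophilic quinone carbon; oxa-Michael addition then closes the pyranone (ring D).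
- Ring order: ring D on ring C, then the ether bridge, then ring B.

Assumption: the target SMILES has no stereocentre, so the compound is achiral and no stereocontrol is needed.

**Step 1**
Reactants: 1 2-methoxy-6-methylphenol
Product: 2 2-methoxy-6-methyl-1,4-benzoquinone
Conditions: Co(salen) (C16H14CoN2O2, 5 mol %), O2 (1 atm), DMF, 25 °C
Reagents that add atoms: dioxygen, O=O
Why: Salcomine-type aerobic oxidation (divalent cobalt carrying O2) of a 2,6-disubstituted phenol places the new oxygen at the free para position and gives the para-quinone, a well-known phenol-to-quinone oxidation.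

**Step 2**
Reactants: 2 2-methoxy-6-methyl-1,4-benzoquinone; 3 3-methylbut-2-enal (prenal)
Product: 5 6-hydroxy-7-methoxy-2,2,5-trimethylchroman-4-one, via acylhydroquinone 4 (not isolated)
Conditions: 3 (5 equiv), Ph2CO (0.2 equiv), PhCF3, hν (>350 nm, Pyrex), 20 °C, Ar; evaporate; p-TsOH·H2O (0.1 equiv), PhMe, 80 °C
Reagents that add atoms: none
Why: Klinger–Kolbe photoacylation (photo-Friedel–Crafts acylation of a quinone) in which the triplet quinone abstracts the formyl hydrogen and the resulting nucleophilic 3-methylbut-2-enoyl radical, an acyl-anion equivalent of the normally electrophilic aldehyde carbon, bonds to electrophilic C5 of the quinone (the only free position on the electron-poor, non-methoxylated C5=C6 bond) to give acylhydroquinone 4, whose hydroxyl ortho to the new ketone then closes the pyranone by acid-catalysed oxa-Michael addition to the β,β-dimethyl enone.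

**Step 3**
Reactants: 6 2,6-difluoro-4-methylbenzaldehyde
Product: 7 2-fluoro-6-methoxy-4-methylbenzaldehyde
Conditions: NaOMe (1.05 equiv), MeOH, 0 → 50 °C
Reagents that add atoms: sodium methoxide, C[O-].[Na+]
Why: Nucleophilic aromatic substitution of one of two equivalent fluorides ortho to the formyl group, which stops at mono-substitution because the methoxy group introduced deactivates the ring toward a second attack.

**Step 4**
Reactants: 7 2-fluoro-6-methoxy-4-methylbenzaldehyde
Product: 8 3-bromo-2-fluoro-6-methoxy-4-methylbenzaldehyde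
Conditions: NBS (1.05 equiv), TFA (0.1 equiv), MeCN, 0 → 25 °C, dark
Reagents that add atoms: N-bromosuccinimide, BrN1C(=O)CCC1=O
Why: Electrophilic aromatic bromination directed para to the methoxy group (the strongest donor), ortho to methyl and meta to the formyl group, as 3-fluoroanisoles brominate para to OMe, which puts bromine between fluorine and methyl where the ester carbon is needed.

**Step 5**
Reactants: 5 6-hydroxy-7-methoxy-2,2,5-trimethylchroman-4-one; 8 3-bromo-2-fluoro-6-methoxy-4-methylbenzaldehyde
Product: 9 3-bromo-6-methoxy-2-[(7-methoxy-2,2,5-trimethyl-4-oxochroman-6-yl)oxy]-4-methylbenzaldehyde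
Conditions: Cs2CO3 (1.5 equiv), DMF, 90 °C, Ar
Reagents that add atoms: none
Why: Nucleophilic aromatic substitution of the small fluoride, activated by the ortho formyl group and the adjacent bromine, by the only free phenoxide of 5 (so the ether oxygen is fixed at C6 of the chromanone), under carbonate conditions that are known to leave enolisable aryl ketones and aryl aldehydes uncondensed while the meta-placed bromide stays inert.

**Step 6**
Reactants: 9 3-bromo-6-methoxy-2-[(7-methoxy-2,2,5-trimethyl-4-oxochroman-6-yl)oxy]-4-methylbenzaldehyde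
Product: 10 3-bromo-6-hydroxy-2-[(7-hydroxy-2,2,5-trimethyl-4-oxochroman-6-yl)oxy]-4-methylbenzaldehyde
Conditions: BBr3 (5 equiv), CH2Cl2, −78 → 0 °C; then H2O
Reagents that add atoms: none
Why: Lewis-acid cleavage of aryl methyl ethers, both of which have a neighbouring oxygen (formyl or aryloxy) that chelates boron and speeds demethylation, while the diaryl ether, the aryl bromide and the chromanone ring oxygen (deactivated as a vinylogous ester) survive.

**Step 7**
Reactants: 10 3-bromo-6-hydroxy-2-[(7-hydroxy-2,2,5-trimethyl-4-oxochroman-6-yl)oxy]-4-methylbenzaldehyde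
Product: 11 Mollicellin A
Conditions: Pd(OAc)2 (5 mol %), Xantphos (7.5 mol %), Et3N (3 equiv), CO (1 atm), PhMe (0.01 M), 100 °C
Reagents that add atoms: carbon monoxide, [C-]#[O+]
Why: Palladium-catalysed carbonylative lactonisation (intramolecular aryloxycarbonylation) in which zerovalent palladium inserts into the C–Br bond, CO inserts, and the phenol on ring C ortho to the ether bridge captures the acylpalladium to close the seven-membered lactone, whereas the salicylaldehyde hydroxyl sits para to the acyl carbon and cannot reach it.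

**Compound list**
1 | 2-methoxy-6-methylphenol | COc1cccc(C)c1O | starting material
2 | 2-methoxy-6-methyl-1,4-benzoquinone | COC1=CC(=O)C=C(C)C1=O | intermediate
3 | 3-methylbut-2-enal (prenal) | CC(C)=CC=O | starting material
4 | 1-(3,6-dihydroxy-4-methoxy-2-methylphenyl)-3-methylbut-2-en-1-one (acylhydroquinone, not isolated) | CC(C)=CC(=O)c1c(C)c(O)c(OC)cc1O | intermediate
5 | 6-hydroxy-7-methoxy-2,2,5-trimethylchroman-4-one | COc1cc2OC(C)(C)CC(=O)c2c(C)c1O | intermediate
6 | 2,6-difluoro-4-methylbenzaldehyde | Cc1cc(F)c(C=O)c(F)c1 | starting material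
7 | 2-fluoro-6-methoxy-4-methylbenzaldehyde | COc1cc(C)cc(F)c1C=O | intermediate
8 | 3-bromo-2-fluoro-6-methoxy-4-methylbenzaldehyde | COc1cc(C)c(Br)c(F)c1C=O | intermediate
9 | 3-bromo-6-methoxy-2-[(7-methoxy-2,2,5-trimethyl-4-oxochroman-6-yl)oxy]-4-methylbenzaldehyde | COc1cc(C)c(Br)c(Oc2c(C)c3C(=O)CC(C)(C)Oc3cc2OC)c1C=O | intermediate
10 | 3-bromo-6-hydroxy-2-[(7-hydroxy-2,2,5-trimethyl-4-oxochroman-6-yl)oxy]-4-methylbenzaldehyde | Oc1cc(C)c(Br)c(Oc2c(C)c3C(=O)CC(C)(C)Oc3cc2O)c1C=O | intermediate
11 | Mollicellin A (achiral) | Cc1cc(O)c(C=O)c2c1C(=O)Oc1cc3c(c(C)c1O2)C(=O)CC(C)(C)O3 | target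

**Step count and risks**
Total steps: 7. Longest linear sequence: 5 steps (1 → 2 → 5 → 9 → 10 → 11; the ring A branch 6 → 7 → 8 → 9 → 10 → 11 is equally long).

Most likely to fail, first: step 2. The acyl radical could enter at C3 beside the methoxy group, and the excited quinone could be diverted into O-acylation or allylic hydrogen abstraction from prenal. The fallback sets out from 2 and returns at 5; it blocks the competing position before the same photoacylation.
- Br2 in CH2Cl2 at 0 °C, then Et3N, brominates the nucleophilic enol-ether carbon of 2 to give 3-bromo-2-methoxy-6-methyl-1,4-benzoquinone F1, which has a single ring C–H left.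
- Irradiation with 3 as before gives 1-(3-bromo-2,5-dihydroxy-4-methoxy-6-methylphenyl)-3-methylbut-2-en-1-one F2.
- Acid closes F2 to 8-bromo-6-hydroxy-7-methoxy-2,2,5-trimethylchroman-4-one F3.
- Hydrogenolysis (H2, Pd/C, NaOAc, EtOH) removes the blocking bromine and delivers 5.

Second: step 5. The ether is tetra-ortho-substituted, the fluoride is only singly carbonyl-activated, and the temperature needed could bring on aldol condensation between the aldehyde and the chromanone methylene. The fallback sets out from 8 and returns at 11; it installs the ester carbon before the coupling so that the fluoride is flanked by two carbonyl groups.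
- Methoxycarbonylation of 8 (Pd(OAc)2, Xantphos, CO, MeOH, Et3N, 70 °C) gives methyl 2-fluoro-3-formyl-4-methoxy-6-methylbenzoate F4.
- Phenol 5 displaces the fluoride of F4 at 40 °C (K2CO3, DMF) to give methyl 3-formyl-4-methoxy-2-[(7-methoxy-2,2,5-trimethyl-4-oxochroman-6-yl)oxy]-6-methylbenzoate F5.
- Excess BBr3 (CH2Cl2, to 25 °C) removes all three methyl groups to give 3-formyl-4-hydroxy-2-[(7-hydroxy-2,2,5-trimethyl-4-oxochroman-6-yl)oxy]-6-methylbenzoic acid F6.
- DCC at high dilution closes the lactone to 11, the classical depsidone ring closure.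

Third: step 7. Oxidative addition into a bromide flanked by aryloxy and methyl groups is slow, and capture of the acylpalladium through a seven-membered transition state may lose to oligoester formation or reduction. The fallback sets out from 10 and returns at 11; it separates carbonylation from ring closure.
- Carbonylation of 10 in the presence of N-hydroxysuccinimide (Pd(OAc)2, Xantphos, CO, Et3N, 70 °C) traps the acylpalladium intermolecularly as 2,5-dioxopyrrolidin-1-yl 3-formyl-4-hydroxy-2-[(7-hydroxy-2,2,5-trimethyl-4-oxochroman-6-yl)oxy]-6-methylbenzoate F7.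
- Et3N and catalytic DMAP in MeCN at high dilution then transfer the acyl group from this active ester to the neighbouring ring C phenol and give 11.

**Further compounds**
F1 | step 2 | 3-bromo-2-methoxy-6-methyl-1,4-benzoquinone | COC1=C(Br)C(=O)C=C(C)C1=O
F2 | step 2 | 1-(3-bromo-2,5-dihydroxy-4-methoxy-6-methylphenyl)-3-methylbut-2-en-1-one | CC(C)=CC(=O)c1c(C)c(O)c(OC)c(Br)c1O
F3 | step 2 | 8-bromo-6-hydroxy-7-methoxy-2,2,5-trimethylchroman-4-one | COc1c(Br)c2OC(C)(C)CC(=O)c2c(C)c1O
F4 | step 5 | methyl 2-fluoro-3-formyl-4-methoxy-6-methylbenzoate | COC(=O)c1c(C)cc(OC)c(C=O)c1F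
F5 | step 5 | methyl 3-formyl-4-methoxy-2-[(7-methoxy-2,2,5-trimethyl-4-oxochroman-6-yl)oxy]-6-methylbenzoate | COC(=O)c1c(C)cc(OC)c(C=O)c1Oc1c(C)c2C(=O)CC(C)(C)Oc2cc1OC
F6 | step 5 | 3-formyl-4-hydroxy-2-[(7-hydroxy-2,2,5-trimethyl-4-oxochroman-6-yl)oxy]-6-methylbenzoic acid | OC(=O)c1c(C)cc(O)c(C=O)c1Oc1c(C)c2C(=O)CC(C)(C)Oc2cc1O
F7 | step 7 | 2,5-dioxopyrrolidin-1-yl 3-formyl-4-hydroxy-2-[(7-hydroxy-2,2,5-trimethyl-4-oxochroman-6-yl)oxy]-6-methylbenzoate | O=C(ON1C(=O)CCC1=O)c1c(C)cc(O)c(C=O)c1Oc1c(C)c2C(=O)CC(C)(C)Oc2cc1O
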